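**Plan**
- Retrosynthetic cuts, in order: the two aryl O–Si bonds; the bond between C11 and the pyran CH2, which leads back to a terminal oxirane; the oxepine C10=C11 alkene (metathesis); the C10=CH2 enol ether, which leads back to a tertiary ester; the ester C–O bond; the diaryl ether C–O bond.
- Enabling feature: in the oxepine, O–C10=C11 is an enol ether. Its β-carbon C11 is pushed by the ether oxygen and by the para-oxygenated ring B on C10. The tertiary ether carbon carries an oxirane whose CH2 lies six atoms from C11, so a Lewis acid can close the dihydropyran at C11–CH2.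
- Forward order: side chain 5 from nerol; rings A (9) and B (11) joined by Ullmann coupling; CHO to CO2H to tertiary ester to 1-alkoxyvinyl arene; metathesis closes the oxepine (third ring); epoxide opening by C11 closes the pyran (fourth ring); desilylation.
- Stereochemistry: both centres come from the Sharpless epoxidation of nerol, which gives (2S,3R). Acid hydrolysis inverts the tertiary carbon to S; the carbinol carbon keeps its oxygen (S). No later step breaks a bond at either centre.

Key step: step 14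

Remark: C10 and C11 are the oxepine alkene carbons in dibenzo[b,f]oxepine numbering (C10 carries the pyran oxygen and ring B, C11 carries the prenylated ring A). The enol ethers 17 to 19 are assumed to be purified on base-washed silica or neutral alumina.

**Step 1**
Reactants: 1 nerol [(2Z)-3,7-dimethylocta-2,6-dien-1-ol]
Product: 2 (2S,3R)-2,3-epoxynerol
Conditions: Ti(OiPr)4 (cat.), L-(+)-diethyl tartrate (cat.), t-BuOOH, 4 Å MS, CH2Cl2, −20 °C
Reagents that add atoms: tert-butyl hydroperoxide, CC(C)(C)OO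
Why: Sharpless asymmetric epoxidation acts only on the allylic-alcohol alkene (the 6,7-alkene stays) and with the L-(+)-tartrate should deliver oxygen to the face of the Z-alkene that gives the (2S,3R)-epoxide, which fixes the absolute configuration of both later stereocentres.

**Step 2**
Reactants: 2 (2S,3R)-2,3-epoxynerol
Product: 3 (2S,3R)-2,3-epoxyneryl 4-methylbenzenesulfonate
Conditions: TsCl, Et3N, DMAP (cat.), CH2Cl2, 0 °C
Reagents that add atoms: 4-methylbenzenesulfonyl chloride, Cc1ccc(cc1)S(Cl)(=O)=O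
Why: Sulfonylation of the primary alcohol makes C1 a leaving group for the later oxirane closure and touches neither stereocentre.

**Step 3**
Reactants: 3 (2S,3R)-2,3-epoxyneryl 4-methylbenzenesulfonate
Product: 4 (2S,3S)-2,3-dihydroxy-3,7-dimethyloct-6-en-1-yl 4-methylbenzenesulfonate
Conditions: HClO4 (cat.), THF–H2O, 0 °C to rt
Reagents that add atoms: water, O
Why: Acid-catalysed epoxide hydrolysis (borderline SN2) should open the protonated oxirane at the tertiary carbon C3 with inversion, so C3 becomes S while C2 keeps its oxygen and its S configuration; the sulfonate inductively disfavours attack at C2.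

**Step 4**
Reactants: 4 (2S,3S)-2,3-dihydroxy-3,7-dimethyloct-6-en-1-yl 4-methylbenzenesulfonate
Product: 5 (2S)-6-methyl-2-[(2S)-oxiran-2-yl]hept-5-en-2-ol
Conditions: K2CO3, MeOH, 0 °C, short reaction time
Reagents that add atoms: none
Why: Intramolecular Williamson etherification (3-exo-tet) of the secondary alkoxide onto the primary tosylate closes the terminal oxirane with retention at C2; the weak base and low temperature keep the tertiary alcohol from migrating the epoxide (Payne rearrangement).

**Step 5**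
Reactants: 6 5-bromo-2,4-dihydroxybenzaldehyde
Product: 7 5-bromo-2-hydroxy-4-(triisopropylsilyloxy)benzaldehyde
Conditions: TIPSCl (1.05 equiv), imidazole, CH2Cl2, 0 °C to rt
Reagents that add atoms: chlorotriisopropylsilane, CC(C)[Si](Cl)(C(C)C)C(C)C
Why: Silylation should take the 4-OH, because the 2-OH is hydrogen-bonded to the formyl group and less nucleophilic.

**Step 6**
Reactants: 7 5-bromo-2-hydroxy-4-(triisopropylsilyloxy)benzaldehyde
Product: 8 2-hydroxy-5-(3-methylbut-2-en-1-yl)-4-(triisopropylsilyloxy)benzaldehyde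
Conditions: tributyl(prenyl)stannane, Pd(PPh3)4 (cat.), LiCl, DMF, 90 °C
Reagents that add atoms: tributyl(3-methylbut-2-en-1-yl)stannane, CCCC[Sn](CCCC)(CCCC)CC=C(C)C
Why: Stille coupling of the aryl bromide with the allylic stannane should transfer the less substituted allyl terminus and give the linear prenyl arene.

**Step 7**
Reactants: 8 2-hydroxy-5-(3-methylbut-2-en-1-yl)-4-(triisopropylsilyloxy)benzaldehyde
Product: 9 2-ethenyl-4-(3-methylbut-2-en-1-yl)-5-(triisopropylsilyloxy)phenol
Conditions: Ph3PCH3Br, NaHMDS (2.4 equiv), THF, 0 °C to rt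
Reagents that add atoms: methyltriphenylphosphonium bromide, C[P+](c1ccccc1)(c1ccccc1)c1ccccc1.[Br-]
Why: Wittig methylenation converts the aldehyde into the styrene; the extra equivalent of base covers the phenol, whose phenoxide does not interfere.

**Step 8**
Reactants: 10 2-bromo-4-hydroxybenzaldehyde
Product: 11 2-bromo-4-(triisopropylsilyloxy)benzaldehyde
Conditions: TIPSCl, imidazole, DMF, rt
Reagents that add atoms: chlorotriisopropylsilane, CC(C)[Si](Cl)(C(C)C)C(C)C
Why: Standard silylation of the only hydroxyl group gives a phenol protecting group that tolerates the later organometallic steps and leaves with fluoride.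

**Step 9**
Reactants: 9 2-ethenyl-4-(3-methylbut-2-en-1-yl)-5-(triisopropylsilyloxy)phenol; 11 2-bromo-4-(triisopropylsilyloxy)benzaldehyde
Product: 12 2-[2-ethenyl-4-(3-methylbut-2-en-1-yl)-5-(triisopropylsilyloxy)phenoxy]-4-(triisopropylsilyloxy)benzaldehyde
Conditions: CuI (cat.), N,N-dimethylglycine (cat.), Cs2CO3, 1,4-dioxane, 90 °C
Reagents that add atoms: none
Why: Ullmann diaryl ether synthesis; the ortho-formyl group activates the aryl bromide, copper does not draw the vinyl group into a Heck reaction, and the medium holds neither fluoride nor hydroxide, so both aryl silyl ethers should persist.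

**Step 10**
Reactants: 12 2-[2-ethenyl-4-(3-methylbut-2-en-1-yl)-5-(triisopropylsilyloxy)phenoxy]-4-(triisopropylsilyloxy)benzaldehyde
Product: 13 2-[2-ethenyl-4-(3-methylbut-2-en-1-yl)-5-(triisopropylsilyloxy)phenoxy]-4-(triisopropylsilyloxy)benzoic acid
Conditions: NaClO2, NaH2PO4, 2-methylbut-2-ene (large excess), t-BuOH–THF–H2O, 0 °C to rt
Reagents that add atoms: sodium chlorite, [Na+].[O-]Cl=O
Why: Pinnick oxidation converts the aldehyde into the acid, and the alkene scavenger removes hypochlorous acid before it can add to the prenyl or vinyl group.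

**Step 11**
Reactants: 13 2-[2-ethenyl-4-(3-methylbut-2-en-1-yl)-5-(triisopropylsilyloxy)phenoxy]-4-(triisopropylsilyloxy)benzoic acid; 5 (2S)-6-methyl-2-[(2S)-oxiran-2-yl]hept-5-en-2-ol
Product: 16 (2S)-6-methyl-2-[(2S)-oxiran-2-yl]hept-5-en-2-yl ester of acid 13, via acid chloride 14 (not isolated), via lithium alkoxide 15 (not isolated)
Conditions: (i) 13, Me2C=C(Cl)NMe2, CH2Cl2, 0 °C; (ii) 5, LiHMDS (1.0 equiv), THF, −78 °C; (iii) add (i) to (ii), −78 to −20 °C
Reagents that add atoms: none
Why: Acylation of a tertiary lithium alkoxide by an acid chloride made under neutral conditions is the standard way to a tertiary ester; at −78 °C the alkoxide should be acylated before it can open the neighbouring oxirane.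

**Step 12**
Reactants: 16 (2S)-6-methyl-2-[(2S)-oxiran-2-yl]hept-5-en-2-yl ester of acid 13
Product: 17 1-alkoxyvinyl arene (the C=O of 16 replaced by C=CH2)
Conditions: Cp2TiMe2 (3 equiv), toluene–THF, 65 °C, dark
Reagents that add atoms: dimethyltitanocene, [Ti+4].[CH3-].[CH3-].c1cc[cH-]c1.c1cc[cH-]c1
Why: Petasis methylenation turns the ester C=O into C=CH2 through the titanium methylidene; the reagent is aluminium-free and not Lewis acidic, which the acid-labile tert-alkyl enol ether and the oxirane need.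

**Step 13**
Reactants: 17 1-alkoxyvinyl arene
Product: 18 10-{[(2S)-6-methyl-2-[(2S)-oxiran-2-yl]hept-5-en-2-yl]oxy}-2-(3-methylbut-2-en-1-yl)-3,7-bis(triisopropylsilyloxy)dibenzo[b,f]oxepine
Conditions: Grubbs II catalyst (cat.), toluene, 70 °C
Reagents that add atoms: none
Why: Ring-closing metathesis of an enol ether with a styrene; ruthenium should load on the monosubstituted styrene, close the seven-membered ring onto the 1-alkoxyvinyl group and release ethene, while the trisubstituted prenyl-type alkenes react far more slowly.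

**Step 14**
Reactants: 18 10-alkoxy-dibenzo[b,f]oxepine with the side-chain oxirane
Product: 19 bis(triisopropylsilyl) ether of the target
Conditions: Me2AlCl (2 equiv), 2,6-di-tert-butyl-4-methylpyridine (0.3 equiv), CH2Cl2, −78 to −30 °C; then Et3N, aq. Rochelle salt
Reagents that add atoms: none
Why: Proposed new method: Me2AlCl binds the oxirane oxygen and C11, the β-carbon of the cyclic enol ether O–C10=C11, attacks the terminal CH2 from the backside in an SN2-like opening, which gives an oxocarbenium ion at C10 (stabilised by the ether oxygen and the para-silyloxy ring B) that loses H-11 to an Al–CH3 group (methane) and so restores the enol ether. The closest known reaction type is the Lewis acid mediated intramolecular Friedel–Crafts (epoxy–arene) cyclisation of aryl glycidyl ethers to chroman-3-ols, together with alkylaluminium chloride promoted epoxide–olefin cyclisation; an enol ether as the π-nucleophile at a primary oxirane carbon is the new element. The one ring that closes is the dihydropyran, in the endo mode of epoxide opening (6-(enolendo)-exo-tet with respect to the bond that leaves). No new stereocentre forms: the C–O bonds at the quaternary carbon and at the carbinol carbon are not touched, so both keep the S configuration set in steps 1 and 3. The step needs attack at CH2 and not at the oxirane CH (that carbon is neopentyl and deactivated by the vicinal ether oxygen, which also retards ionisation of the tertiary C–O bond), and attack by C11 and not by the 6,7-alkene, which is also six atoms away but is a far weaker nucleophile than the donor-substituted enol ether.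

**Step 15**
Reactants: 19 bis(triisopropylsilyl) ether of the target
Product: 20 target CNP0185870.1
Conditions: TBAF, AcOH (1:1, 2.5 equiv), THF, 0 °C
Reagents that add atoms: none
Why: Fluoride cleaves both aryl silyl ethers, and the acetic acid buffer keeps the enol ether and the prenylated phenol away from strong base and from strong acid.

**Compound list**
1 | nerol, (2Z)-3,7-dimethylocta-2,6-dien-1-ol | CC(C)=CCC/C(C)=C\CO | starting material
2 | [(2S,3R)-3-methyl-3-(4-methylpent-3-en-1-yl)oxiran-2-yl]methanol | OC[C@@H]1O[C@]1(C)CCC=C(C)C | intermediate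
3 | [(2S,3R)-3-methyl-3-(4-methylpent-3-en-1-yl)oxiran-2-yl]methyl 4-methylbenzenesulfonate | Cc1ccc(cc1)S(=O)(=O)OC[C@@H]1O[C@]1(C)CCC=C(C)C | intermediate
4 | (2S,3S)-2,3-dihydroxy-3,7-dimethyloct-6-en-1-yl 4-methylbenzenesulfonate | Cc1ccc(cc1)S(=O)(=O)OC[C@H](O)[C@@](C)(O)CCC=C(C)C | intermediate
5 | (2S)-6-methyl-2-[(2S)-oxiran-2-yl]hept-5-en-2-ol | CC(C)=CCC[C@](C)(O)[C@@H]1CO1 | intermediate
6 | 5-bromo-2,4-dihydroxybenzaldehyde | O=Cc1cc(Br)c(O)cc1O | starting material
7 | 5-bromo-2-hydroxy-4-(triisopropylsilyloxy)benzaldehyde | O=Cc1cc(Br)c(O[Si](C(C)C)(C(C)C)C(C)C)cc1O | intermediate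
8 | 2-hydroxy-5-(3-methylbut-2-en-1-yl)-4-(triisopropylsilyloxy)benzaldehyde | O=Cc1cc(CC=C(C)C)c(O[Si](C(C)C)(C(C)C)C(C)C)cc1O | intermediate
9 | 2-ethenyl-4-(3-methylbut-2-en-1-yl)-5-(triisopropylsilyloxy)phenol | C=Cc1cc(CC=C(C)C)c(O[Si](C(C)C)(C(C)C)C(C)C)cc1O | intermediate
10 | 2-bromo-4-hydroxybenzaldehyde | O=Cc1ccc(O)cc1Br | starting material
11 | 2-bromo-4-(triisopropylsilyloxy)benzaldehyde | O=Cc1ccc(O[Si](C(C)C)(C(C)C)C(C)C)cc1Br | intermediate
12 | 2-[2-ethenyl-4-(3-methylbut-2-en-1-yl)-5-(triisopropylsilyloxy)phenoxy]-4-(triisopropylsilyloxy)benzaldehyde | O=Cc1ccc(O[Si](C(C)C)(C(C)C)C(C)C)cc1Oc1cc(O[Si](C(C)C)(C(C)C)C(C)C)c(CC=C(C)C)cc1C=C | intermediate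
13 | 2-[2-ethenyl-4-(3-methylbut-2-en-1-yl)-5-(triisopropylsilyloxy)phenoxy]-4-(triisopropylsilyloxy)benzoic acid | OC(=O)c1ccc(O[Si](C(C)C)(C(C)C)C(C)C)cc1Oc1cc(O[Si](C(C)C)(C(C)C)C(C)C)c(CC=C(C)C)cc1C=C | intermediate
14 | acid chloride of 13 | ClC(=O)c1ccc(O[Si](C(C)C)(C(C)C)C(C)C)cc1Oc1cc(O[Si](C(C)C)(C(C)C)C(C)C)c(CC=C(C)C)cc1C=C | intermediate
15 | lithium alkoxide of 5 | CC(C)=CCC[C@](C)([O-])[C@@H]1CO1.[Li+] | intermediate
16 | (2S)-6-methyl-2-[(2S)-oxiran-2-yl]hept-5-en-2-yl 2-[2-ethenyl-4-(3-methylbut-2-en-1-yl)-5-(triisopropylsilyloxy)phenoxy]-4-(triisopropylsilyloxy)benzoate | CC(C)=CCC[C@](C)(OC(=O)c1ccc(O[Si](C(C)C)(C(C)C)C(C)C)cc1Oc1cc(O[Si](C(C)C)(C(C)C)C(C)C)c(CC=C(C)C)cc1C=C)[C@@H]1CO1 | intermediate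
17 | 1-alkoxyvinyl arene: the ester C=O of 16 replaced by C=CH2 | CC(C)=CCC[C@](C)(OC(=C)c1ccc(O[Si](C(C)C)(C(C)C)C(C)C)cc1Oc1cc(O[Si](C(C)C)(C(C)C)C(C)C)c(CC=C(C)C)cc1C=C)[C@@H]1CO1 | intermediate
18 | 10-{[(2S)-6-methyl-2-[(2S)-oxiran-2-yl]hept-5-en-2-yl]oxy}-2-(3-methylbut-2-en-1-yl)-3,7-bis(triisopropylsilyloxy)dibenzo[b,f]oxepine | CC(C)=CCC[C@](C)(OC1=Cc2cc(CC=C(C)C)c(O[Si](C(C)C)(C(C)C)C(C)C)cc2Oc2cc(O[Si](C(C)C)(C(C)C)C(C)C)ccc12)[C@@H]1CO1 | intermediate
19 | target with both phenols as triisopropylsilyl ethers; (2S,3S)-3-hydroxy-2-methyl-2-(4-methylpent-3-en-1-yl)dihydropyran fused at the oxepine C10=C11 bond | CC(C)=CCC[C@]1(C)OC2=C(C[C@@H]1O)c1cc(CC=C(C)C)c(O[Si](C(C)C)(C(C)C)C(C)C)cc1Oc1cc(O[Si](C(C)C)(C(C)C)C(C)C)ccc12 | intermediate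
20 | CNP0185870.1; (2S,3S)-pyrano-fused dibenzo[b,f]oxepine diol with a prenyl group on ring A | CC(C)=CCC[C@]1(C)OC2=C(C[C@@H]1O)c1cc(CC=C(C)C)c(O)cc1Oc1cc(O)ccc12 | target

**Step count**
Total: 15 steps. Longest linear sequence: 10 steps (5, 6, 7, 9, 10, 11, 12, 13, 14, 15).

**Steps most likely to fail**

1. Step 14. Chloride may be delivered from aluminium to the activated oxirane, or the tert-alkyl enol ether may be protonated or ionised before the C–C bond forms; the 6,7-alkene may also close onto the oxirane. The fallback uses known chemistry and sets out from 18. Bromination of the enol ether β-carbon with N-bromosuccinimide and 2,6-lutidine (CH2Cl2, −78 °C; addition of bromine at C11 and loss of H-11) should give the 11-bromo enol ether F1. Bromine–lithium exchange with t-BuLi (THF, −78 °C), then BF3·OEt2, should make the vinyllithium open the oxirane at its terminal carbon (Parham-type cyclisation). This comes back to the route at 19.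

2. Step 12. The oxophilic titanium methylidene may insert into or deoxygenate the terminal oxirane while the hindered tertiary ester reacts slowly. The fallback carries the oxirane in masked form and sets out from 4. Silylation of the secondary hydroxyl (TESOTf, 2,6-lutidine, −78 °C) should give the (2S,3S)-3-hydroxy-2-(triethylsilyloxy) tosylate F2. Its lithium alkoxide, acylated with acid chloride 14 at −78 °C, should give the tertiary ester F3. Petasis methylenation should give the 1-alkoxyvinyl arene F4, and ring-closing metathesis the dibenzoxepine F5, which still holds the silyloxy tosylate. TBAF should then remove all three silyl groups, and the freed secondary alkoxide should close the oxirane to give the bis-phenol epoxide F6. Resilylation of the two phenols (TIPSCl, imidazole) comes back to the route at 18.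

3. Step 11. The oxirane may migrate onto the tertiary lithium alkoxide (Payne rearrangement) before the slow acylation by the hindered acid chloride, so that the primary alkoxide is acylated instead. The fallback acylates an alkoxide that has no oxirane next to it and sets out from 2. Acid hydrolysis (HClO4, THF–H2O; inversion at C3) should give (2S,3S)-3,7-dimethyloct-6-ene-1,2,3-triol F7. Kinetic acetalisation (2-methoxypropene, PPTS, 0 °C) should give the terminal acetonide F8 with the tertiary hydroxyl free. Its lithium alkoxide and acid chloride 14 should give the acetonide ester F9. Mild acid (AcOH–H2O, 40 °C) should give the diol ester F10. Mitsunobu cyclodehydration (PPh3, DIAD), which activates the primary hydroxyl and retains C2, comes back to the route at 16.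

**Further compounds**
F1 | step 14 | 11-bromo-10-{[(2S)-6-methyl-2-[(2S)-oxiran-2-yl]hept-5-en-2-yl]oxy}-2-(3-methylbut-2-en-1-yl)-3,7-bis(triisopropylsilyloxy)dibenzo[b,f]oxepine | CC(C)=CCC[C@](C)(OC1=C(Br)c2cc(CC=C(C)C)c(O[Si](C(C)C)(C(C)C)C(C)C)cc2Oc2cc(O[Si](C(C)C)(C(C)C)C(C)C)ccc12)[C@@H]1CO1
F2 | step 12 | (2S,3S)-3-hydroxy-3,7-dimethyl-2-(triethylsilyloxy)oct-6-en-1-yl 4-methylbenzenesulfonate | Cc1ccc(cc1)S(=O)(=O)OC[C@H](O[Si](CC)(CC)CC)[C@@](C)(O)CCC=C(C)C
F3 | step 12 | ester of acid 13 with the tertiary hydroxyl of F2 | Cc1ccc(cc1)S(=O)(=O)OC[C@H](O[Si](CC)(CC)CC)[C@@](C)(OC(=O)c1ccc(O[Si](C(C)C)(C(C)C)C(C)C)cc1Oc1cc(O[Si](C(C)C)(C(C)C)C(C)C)c(CC=C(C)C)cc1C=C)CCC=C(C)C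
F4 | step 12 | 1-alkoxyvinyl arene from F3 (C=O replaced by C=CH2) | Cc1ccc(cc1)S(=O)(=O)OC[C@H](O[Si](CC)(CC)CC)[C@@](C)(OC(=C)c1ccc(O[Si](C(C)C)(C(C)C)C(C)C)cc1Oc1cc(O[Si](C(C)C)(C(C)C)C(C)C)c(CC=C(C)C)cc1C=C)CCC=C(C)C
F5 | step 12 | 10-alkoxy-dibenzo[b,f]oxepine with the (2S,3S)-2-(triethylsilyloxy)-1-tosyloxy side chain | Cc1ccc(cc1)S(=O)(=O)OC[C@H](O[Si](CC)(CC)CC)[C@@](C)(OC1=Cc2cc(CC=C(C)C)c(O[Si](C(C)C)(C(C)C)C(C)C)cc2Oc2cc(O[Si](C(C)C)(C(C)C)C(C)C)ccc12)CCC=C(C)C
F6 | step 12 | 10-{[(2S)-6-methyl-2-[(2S)-oxiran-2-yl]hept-5-en-2-yl]oxy}-2-(3-methylbut-2-en-1-yl)dibenzo[b,f]oxepine-3,7-diol | CC(C)=CCC[C@](C)(OC1=Cc2cc(CC=C(C)C)c(O)cc2Oc2cc(O)ccc12)[C@@H]1CO1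
F7 | step 11 | (2S,3S)-3,7-dimethyloct-6-ene-1,2,3-triol | OC[C@H](O)[C@@](C)(O)CCC=C(C)C
F8 | step 11 | (2S)-2-[(4S)-2,2-dimethyl-1,3-dioxolan-4-yl]-6-methylhept-5-en-2-ol | CC(C)=CCC[C@](C)(O)[C@@H]1COC(C)(C)O1
F9 | step 11 | ester of acid 13 with the tertiary hydroxyl of F8 | CC(C)=CCC[C@](C)(OC(=O)c1ccc(O[Si](C(C)C)(C(C)C)C(C)C)cc1Oc1cc(O[Si](C(C)C)(C(C)C)C(C)C)c(CC=C(C)C)cc1C=C)[C@@H]1COC(C)(C)O1
F10 | step 11 | (2S,3S)-1,2-dihydroxy-3,7-dimethyloct-6-en-3-yl ester of acid 13 | CC(C)=CCC[C@](C)(OC(=O)c1ccc(O[Si](C(C)C)(C(C)C)C(C)C)cc1Oc1cc(O[Si](C(C)C)(C(C)C)C(C)C)c(CC=C(C)C)cc1C=C)[C@@H](O)CO
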